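Everything rests on removing the lone benzylic hydroxyl, which leads back to the achiral triphenol 15. In the forward sense an S-selective flavin-dependent 4-alkylphenol oxidase turns one enantiotopic C–H of the ring A benzylic CH2 into C–OH, creating the only stereocentre on the unprotected macrocycle in one operation. The step exploits the position of this CH2 on the ring A carbon para to the free central hydroxyl (flanked by the second hydroxyl and the aryloxy oxygen), the only site able to form a p-quinone methide. The triphenol itself comes from four purchased benzene rings through two SNAr etherifications, one olefination and an 18-membered Wurtz-type closure.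

Key step: step 11

Assumption: compounds 1, 2, 7 and 8 are catalogue chemicals, and the S-selective enzyme variant for step 11 is prepared beforehand by screening and directed evolution of S-selective family members; its production is not counted as a synthetic step.

Step 1
Reactants: 1 methyl 3-hydroxy-4,5-dimethoxybenzoate (ring A); 2 4-fluorobenzaldehyde (ring B)
Product: 3 methyl 3-(4-formylphenoxy)-4,5-dimethoxybenzoate
Conditions: K2CO3, DMF, 120 °C
Reagents that add atoms: none
Why: Nucleophilic aromatic substitution (SNAr), in which the para-formyl group stabilises the Meisenheimer adduct so that the phenoxide of 1 displaces fluoride, while the methyl ester and the non-enolisable aldehyde tolerate anhydrous carbonate.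

Step 2
Reactants: 3 methyl 3-(4-formylphenoxy)-4,5-dimethoxybenzoate
Product: 4 methyl 3-[4-(hydroxymethyl)phenoxy]-4,5-dimethoxybenzoate
Conditions: NaBH4, MeOH/THF, 0 °C
Reagents that add atoms: none
Why: Chemoselective borohydride reduction, since NaBH4 at 0 °C reduces the aryl aldehyde much faster than the methyl benzoate.

Step 3
Reactants: 4 methyl 3-[4-(hydroxymethyl)phenoxy]-4,5-dimethoxybenzoate
Product: 6 methyl 3-[4-(diethoxyphosphorylmethyl)phenoxy]-4,5-dimethoxybenzoate (benzyl phosphonate), via benzyl diethyl phosphite 5 (not isolated)
Conditions: P(OEt)3, ZnI2, toluene, reflux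
Reagents that add atoms: triethyl phosphite, CCOP(OCC)OCC
Why: ZnI2-mediated direct phosphonylation of a benzylic alcohol (Arbuzov-type rearrangement): exchange with triethyl phosphite gives the mixed phosphite, whose electron-rich para-aryloxybenzyl group shifts from oxygen to phosphorus under Lewis acid activation, so no separate halide step is needed and the ester and ethers are left alone.

Step 4
Reactants: 7 2-fluoro-3-methoxybenzaldehyde (ring C); 8 methyl 3-hydroxybenzoate (ring D)
Product: 9 methyl 3-(2-formyl-6-methoxyphenoxy)benzoate
Conditions: Cs2CO3, DMF, 100 °C
Reagents that add atoms: none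
Why: SNAr in which the ortho-formyl group activates the fluoride of 7 towards the phenoxide of 8, with Cs2CO3 allowing a moderate temperature despite the flanking methoxy group.

Step 5
Reactants: 6 methyl 3-[4-(diethoxyphosphorylmethyl)phenoxy]-4,5-dimethoxybenzoate; 9 methyl 3-(2-formyl-6-methoxyphenoxy)benzoate
Product: 10 methyl 3-[4-[(E)-2-[3-methoxy-2-(3-methoxycarbonylphenoxy)phenyl]ethenyl]phenoxy]-4,5-dimethoxybenzoate (open-chain stilbene diester)
Conditions: NaOMe, DMF, 0 °C to rt
Reagents that add atoms: none
Why: Horner–Wadsworth–Emmons olefination, in which the benzylic phosphonate anion adds to the aldehyde much faster than to either non-enolisable methyl ester and methoxide cannot scramble the methyl esters; the E alkene is expected, but its geometry is lost in the next step anyway.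

Step 6
Reactants: 10 open-chain (E)-stilbene diester
Product: 11 methyl 3-[4-[2-[3-methoxy-2-(3-methoxycarbonylphenoxy)phenyl]ethyl]phenoxy]-4,5-dimethoxybenzoate (bibenzyl diester)
Conditions: H2 (1 atm), Pd/C, EtOAc, rt
Reagents that add atoms: none
Why: Heterogeneous catalytic hydrogenation saturates the stilbene C=C while esters, methyl ethers and diaryl ethers are untouched, and running it before the ester reduction avoids benzylic C–O hydrogenolysis.

Step 7
Reactants: 11 bibenzyl diester
Product: 12 [3-[4-[2-[2-[3-(hydroxymethyl)phenoxy]-3-methoxyphenyl]ethyl]phenoxy]-4,5-dimethoxyphenyl]methanol (open-chain diol)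
Conditions: LiAlH4, THF, 0 °C to rt
Reagents that add atoms: none
Why: Hydride reduction of both methyl benzoates to benzylic alcohols in one operation; the two ends need no differentiation because both become the same leaving group.

Step 8
Reactants: 12 open-chain diol
Product: 13 5-(bromomethyl)-1-[4-[2-[2-[3-(bromomethyl)phenoxy]-3-methoxyphenyl]ethyl]phenoxy]-2,3-dimethoxybenzene (open-chain bis(benzyl bromide))
Conditions: PBr3, CH2Cl2, 0 °C to rt
Reagents that add atoms: phosphorus tribromide, BrP(Br)Br
Why: Bromination of benzylic alcohols with PBr3 (SN2 displacement of the phosphite ester by bromide) converts both hydroxymethyl groups; the crude dibromide is used at once because the trioxygenated ring A makes its benzylic bromide reactive.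

Step 9
Reactants: 13 open-chain bis(benzyl bromide)
Product: 14 tri-O-methyl ether (18-membered macrocycle)
Conditions: Na, tetraphenylethylene, THF, −78 °C, syringe-pump addition of 13 under high dilution
Reagents that add atoms: none
Why: Intramolecular Wurtz-type reductive coupling, in which the sodium tetraphenylethylene electron carrier reduces one benzylic bromide to a benzyl anion (or radical) that displaces the other bromide, closing the 18-membered ring end to end at the ethano bridge between rings A and D, a closure type with precedent for macrocyclic bis(bibenzyls).

Step 10
Reactants: 14 macrocyclic tri-O-methyl ether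
Product: 15 achiral triphenol
Conditions: BBr3, CH2Cl2, −78 °C to rt; then H2O
Reagents that add atoms: none
Why: Lewis acid ether cleavage, in which BBr3 binds each methoxy oxygen and bromide removes the methyl group by SN2, while the diaryl ethers cannot react this way and survive; aqueous work-up hydrolyses the aryl borates to the free phenols.

Step 11
Reactants: 15 achiral triphenol
Product: 17 (S)-benzylic alcohol (target CNP0333307.1), via ring A p-quinone methide 16 (not isolated)
Conditions: S-selective vanillyl alcohol oxidase-type variant (covalently bound FAD, relocated active-site base, enlarged pocket), O2 (air), catalase, KH2PO4/K2HPO4 buffer pH 7.5, 10% DMSO, 25 °C, dark; extraction at neutral pH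
Reagents that add atoms: water, O
Why: Proposed new method: the enzyme should bind the ring A phenol of 15 as its phenolate, take a hydride from the para benzylic CH2 onto the flavin to give the planar p-quinone methide 16, and let an active-site carboxylate activate water for 1,6-addition at the exocyclic carbon, with O2 reoxidising the reduced flavin and catalase removing the peroxide. The closest known reaction type is the enantioselective benzylic hydroxylation of 4-ethylphenol, 4-propylphenol and related 4-alkylphenols by this enzyme family, which has not been shown for a macrocyclic bis(bibenzyl) or for a phenol flanked by hydroxyl and aryloxy groups, so an enlarged, evolved pocket is needed. No ring is closed in this step, because the macrocycle is already complete. The new stereocentre is set by the enzyme alone: the side of the bound quinone methide on which the water-activating base sits fixes the face of attack, and an S-selective parent is required (p-cresol methylhydroxylase type, or a vanillyl alcohol oxidase variant of the Asp170Ser/Thr457Glu type with the base moved to the opposite face); the priority order OH > ring A > CH2Ar > H equals that of the model product (S)-1-(4-hydroxyphenyl)ethanol, so the descriptor carries over. Site selectivity among the four benzylic CH2 groups comes from the substrate, since only the ring A CH2 is para to a free hydroxyl: ring B carries only an ether oxygen, the ring C benzylic carbon is meta to its hydroxyl and ortho to an ether oxygen, and the ring D one is meta to an ether oxygen. The reaction should be stopped at full conversion to limit proton loss from 16 to the macrocyclic stilbene and further oxidation of the carbinol to the ketone.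

Compound list
1 | methyl 3-hydroxy-4,5-dimethoxybenzoate | COC(=O)c1cc(O)c(OC)c(OC)c1 | starting material
2 | 4-fluorobenzaldehyde | O=Cc1ccc(F)cc1 | starting material
3 | methyl 3-(4-formylphenoxy)-4,5-dimethoxybenzoate | COC(=O)c1cc(OC)c(OC)c(Oc2ccc(C=O)cc2)c1 | intermediate
4 | methyl 3-[4-(hydroxymethyl)phenoxy]-4,5-dimethoxybenzoate | COC(=O)c1cc(OC)c(OC)c(Oc2ccc(CO)cc2)c1 | intermediate
5 | benzyl diethyl phosphite of 4 (ArCH2–O–P(OEt)2) | COC(=O)c1cc(OC)c(OC)c(Oc2ccc(COP(OCC)OCC)cc2)c1 | intermediate (not isolated)
6 | methyl 3-[4-(diethoxyphosphorylmethyl)phenoxy]-4,5-dimethoxybenzoate | COC(=O)c1cc(OC)c(OC)c(Oc2ccc(CP(=O)(OCC)OCC)cc2)c1 | intermediate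
7 | 2-fluoro-3-methoxybenzaldehyde | COc1cccc(C=O)c1F | starting material
8 | methyl 3-hydroxybenzoate | COC(=O)c1cccc(O)c1 | starting material
9 | methyl 3-(2-formyl-6-methoxyphenoxy)benzoate | COC(=O)c1cccc(Oc2c(C=O)cccc2OC)c1 | intermediate
10 | open-chain (E)-stilbene diester joining rings B and C | COC(=O)c1cc(OC)c(OC)c(Oc2ccc(/C=C/c3cccc(OC)c3Oc3cccc(C(=O)OC)c3)cc2)c1 | intermediate
11 | open-chain bibenzyl diester | COC(=O)c1cc(OC)c(OC)c(Oc2ccc(CCc3cccc(OC)c3Oc3cccc(C(=O)OC)c3)cc2)c1 | intermediate
12 | open-chain diol (both esters reduced to CH2OH) | OCc1cc(OC)c(OC)c(Oc2ccc(CCc3cccc(OC)c3Oc3cccc(CO)c3)cc2)c1 | intermediate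
13 | open-chain bis(benzyl bromide) | BrCc1cc(OC)c(OC)c(Oc2ccc(CCc3cccc(OC)c3Oc3cccc(CBr)c3)cc2)c1 | intermediate
14 | macrocyclic tri-O-methyl ether | COc1cc2cc(c1OC)Oc1ccc(cc1)CCc1cccc(OC)c1Oc1cccc(c1)CC2 | intermediate
15 | achiral triphenol | Oc1cc2cc(c1O)Oc1ccc(cc1)CCc1cccc(O)c1Oc1cccc(c1)CC2 | intermediate
16 | ring A p-quinone methide of 15 (exocyclic C=C towards the ring D methylene, geometry not defined) | OC1=CC2=CCc3cccc(c3)Oc3c(O)cccc3CCc3ccc(cc3)OC(=C2)C1=O | intermediate (not isolated)
17 | CNP0333307.1, (S)-benzylic alcohol (OH on the bridge carbon attached to ring A) | Oc1cc2cc(c1O)Oc1ccc(cc1)CCc1cccc(O)c1Oc1cccc(c1)C[C@@H]2O | target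

Total step count: 11
Longest linear sequence: 10 steps (steps 1, 2, 3, 5, 6, 7, 8, 9, 10, 11, from compounds 1 and 2); step 4 is a one-step side branch.

Steps most likely to fail

1. Step 11 (proposed new method). The macrocycle may not fit the active site, so turnover could be absent or slow. Facial control could be incomplete. The quinone methide could lose a proton to give the macrocyclic stilbene, the carbinol could be oxidised further to the ketone, and the catechol could autoxidise. The native vanillyl alcohol oxidase and the 4-ethylphenol methylenehydroxylase type give the R alcohol with 4-ethylphenol and would give the wrong enantiomer as they stand. Fallback by known chemistry, setting out from 14 and returning at 17: the doubly flanked, out-of-plane central methoxy group of ring A would be cleaved selectively (AlCl3, CH2Cl2, 0 °C) to give the ring A monophenol F1. DDQ in wet dioxane would oxidise its para benzylic CH2, through the quinone methide and the carbinol, to the macrocyclic aryl ketone F2. BBr3 would then remove the two remaining methyl groups, which the ketone tolerates, to give the trihydroxy ketone F3. Noyori-type asymmetric transfer hydrogenation (RuCl[(S,S)-TsDPEN](p-cymene), HCO2Na, water/DMF, near neutral pH) would reduce the ketone to 17; the S alcohol is expected by analogy with aryl alkyl ketones.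

2. Step 9. Intermolecular coupling to oligomers, reduction of a C–Br bond to a methyl group, or reductive cleavage of a diaryl ether by the electron carrier could outrun ring closure. Fallback, setting out from 12 and returning at 14: MnO2 in CH2Cl2 would oxidise both benzylic alcohols to the dialdehyde F4. Intramolecular McMurry coupling (TiCl4, Zn, pyridine, THF, reflux, high dilution) would close the ring as the macrocyclic stilbene F5. Hydrogenation (H2, Pd/C, EtOAc) would then give 14.

3. Step 4. Substitution at a fluoride flanked by formyl and methoxy groups may be sluggish, and acyl transfer between the phenoxide and the methyl ester could release methoxide that competes for the fluoride. Fallback, setting out from 8 and returning at 9: copper-catalysed Ullmann-type diaryl ether coupling of 8 with purchased 2-bromo-3-methoxybenzaldehyde F6 (CuI, N,N-dimethylglycine, Cs2CO3, dioxane, 90 °C), where the ortho-formyl group assists the coupling and no SNAr activation is needed.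

Further compounds
F1 | step 11 | macrocycle with the central ring A hydroxyl free and methyl ethers on the outer ring A oxygen and on ring C | COc1cc2cc(c1O)Oc1ccc(cc1)CCc1cccc(OC)c1Oc1cccc(c1)CC2
F2 | step 11 | macrocyclic aryl ketone (C=O at the ring A benzylic carbon) of F1 | COc1cc2cc(c1O)Oc1ccc(cc1)CCc1cccc(OC)c1Oc1cccc(c1)CC2=O
F3 | step 11 | trihydroxy ketone (ring A benzylic ketone of 15) | Oc1cc2cc(c1O)Oc1ccc(cc1)CCc1cccc(O)c1Oc1cccc(c1)CC2=O
F4 | step 9 | open-chain dialdehyde from 12 | O=Cc1cc(OC)c(OC)c(Oc2ccc(CCc3cccc(OC)c3Oc3cccc(C=O)c3)cc2)c1
F5 | step 9 | macrocyclic stilbene tri-O-methyl ether (C=C between rings A and D, geometry not fixed) | COc1cc2cc(c1OC)Oc1ccc(cc1)CCc1cccc(OC)c1Oc1cccc(c1)C=C2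
F6 | step 4 | 2-bromo-3-methoxybenzaldehyde (purchased) | COc1cccc(C=O)c1Br
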